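The oxane ring (O1, C2–C6) is read as a 6-hydroxy-2H-pyran-3(6H)-one: C5, the alkylidene carbon, is a latent ketone next to the O1–C6H2 unit, the pyridone-bearing C2 is a latent lactol carbon, and C3 is the β-carbon of an enone. This pyranone is not closed as a six-membered ring; it arises by oxidative ring expansion (Achmatowicz rearrangement) of furfuryl alcohol, whose furan already holds C2–C5 and whose CH2OH becomes C6–O1. One operation thus gives the ring, the ketone, the enone and the anomeric handle. A catalytic dynamic acylation then sets one stereocentre, which is relayed to C3 (anti cuprate addition) and to C2 (C-glycosylation); the ketone directs the Z-selective Wittig.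

Key step: step 1

Assumption: (R)-2-methylbutanoic acid is taken as a commercial single-enantiomer building block.

Step 1
Reactants: 1 furfuryl alcohol
Product: 3 6-hydroxy-2H-pyran-3(6H)-one (racemic lactol), via (Z)-5-hydroxy-4-oxopent-2-enal 2 (not isolated)
Conditions: NBS, NaHCO3, THF/H2O (4:1), 0 °C
Reagents that add atoms: water, SMILES O
Why: NBS delivers electrophilic bromine to the furan and water adds at the 2,5-positions; the resulting 2,5-dihydrofuran hemiacetal opens to the (Z)-enedione 2, and its primary hydroxyl then adds to the aldehyde to give lactol 3. The closest known reaction type is the Achmatowicz rearrangement of furfuryl alcohols itself, so the step stays within known chemistry. The six-membered ring closes by 6-exo-trig hemiacetalisation, in which the former carbinol oxygen becomes O1 and the aldehyde carbon becomes C2, so the five-membered furan is expanded by one atom. The only new stereocentre is the anomeric carbon; it forms as a racemic lactol that epimerises through 2 and is deliberately left uncontrolled, because step 2 resolves it dynamically. The step needs chemoselective oxidation of the furan beside the primary alcohol and a Z-enedione for ring closure: the electron-rich furan is the most oxidisable site, and the Z geometry is inherited from the ring.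

Step 2
Reactants: 3 6-hydroxy-2H-pyran-3(6H)-one
Product: 4 (S)-5-oxo-5,6-dihydro-2H-pyran-2-yl 2-methylpropanoate
Conditions: (i-PrCO)2O, benzotetramisole (2 mol %, the enantiomer that gives the S ester), i-Pr2NEt, toluene, 0 °C
Reagents that add atoms: isobutyric anhydride, SMILES CC(C)C(=O)OC(=O)C(C)C
Why: Dynamic kinetic asymmetric acylation of a lactol: the enantiomers of 3 interconvert through the open hydroxy-enedione while the chiral isothiourea acyl-transfer catalyst acylates one of them faster, which should set the anomeric stereocentre (S) as the only catalyst-derived stereocentre of the ring.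

Step 3
Reactants: 4 (S)-5-oxo-5,6-dihydro-2H-pyran-2-yl 2-methylpropanoate
Product: 5 (R)-6-(benzyloxy)-2H-pyran-3(6H)-one
Conditions: BnOH, Pd2(dba)3·CHCl3 (2.5 mol %), PPh3 (10 mol %), CH2Cl2, 0 °C
Reagents that add atoms: benzyl alcohol, SMILES OCc1ccccc1
Why: Tsuji–Trost allylic substitution at the anomeric carbon: ionisation by the palladium catalyst with inversion and outer-sphere attack of the alcohol with a second inversion should give net retention, so the benzyloxy group takes the place of the ester (the descriptor changes to R only through the priority rules).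

Step 4
Reactants: 5 (R)-6-(benzyloxy)-2H-pyran-3(6H)-one
Product: 6 (5R,6R)-6-(benzyloxy)-5-methyldihydro-2H-pyran-3(4H)-one
Conditions: Me2CuLi (from MeLi and CuI), Et2O, −78 °C; aq. NH4Cl
Reagents that add atoms: lithium dimethylcuprate, SMILES [Li+].C[Cu-]C
Why: Conjugate (1,4-) addition of lithium dimethylcuprate to the enone should occur anti to the neighbouring pseudoaxial benzyloxy group, so the methyl-bearing centre (5R) is set by substrate control from the anomeric centre.

Step 5
Reactants: 7 5-bromo-2,4-dimethoxypyridine; 8 phenylboronic acid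
Product: 9 2,4-dimethoxy-5-phenylpyridine
Conditions: Pd(PPh3)4 (3 mol %), K2CO3, dioxane/H2O, 90 °C
Reagents that add atoms: none
Why: Suzuki–Miyaura coupling at the C–Br bond installs the 5-phenyl group; no stereocentre is formed.

Step 6
Reactants: 9 2,4-dimethoxy-5-phenylpyridine
Product: 10 2,4-dimethoxy-5-phenylpyridine 1-oxide
Conditions: mCPBA, CH2Cl2, 0 → 23 °C
Reagents that add atoms: mCPBA, SMILES OOC(=O)c1cccc(Cl)c1
Why: Peracid N-oxidation of the electron-rich 2,4-dialkoxypyridine puts the future N-hydroxyl oxygen in place.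

Step 7
Reactants: 10 2,4-dimethoxy-5-phenylpyridine 1-oxide
Product: 11 1,4-dihydroxy-5-phenylpyridin-2(1H)-one
Conditions: 48% aq. HBr, AcOH, 100 °C
Reagents that add atoms: none
Why: Acidic ether cleavage (SN2 attack of bromide on the O-methyl groups of the protonated substrate) converts the 2-methoxy N-oxide into the cyclic hydroxamic acid and frees the 4-hydroxyl, which makes C-3 a strong carbon nucleophile.

Step 8
Reactants: 6 (5R,6R)-6-(benzyloxy)-5-methyldihydro-2H-pyran-3(4H)-one; 11 1,4-dihydroxy-5-phenylpyridin-2(1H)-one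
Product: 12 (5R,6R)-6-(1,4-dihydroxy-2-oxo-5-phenyl-1,2-dihydropyridin-3-yl)-5-methyldihydro-2H-pyran-3(4H)-one
Conditions: TfOH (0.2 equiv), 4 Å MS, MeCN, 0 → 40 °C
Reagents that add atoms: none
Why: Friedel–Crafts-type aryl C-glycosylation: acid ionises the benzyl acetal to the cyclic oxocarbenium ion, C-3 of the 4-hydroxypyridone attacks it (O-linked adducts revert under the acid), and the aryl group should end trans to the neighbouring methyl group (diequatorial, the known thermodynamic outcome of acid-mediated anomerisation of ortho-hydroxyaryl C-glycosides), so the new centre (6R) is set by the methyl-bearing centre.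

Step 9
Reactants: 12 (5R,6R)-6-(1,4-dihydroxy-2-oxo-5-phenyl-1,2-dihydropyridin-3-yl)-5-methyldihydro-2H-pyran-3(4H)-one
Product: 13 (5R,6R)-6-[1,4-bis(allyloxy)-2-oxo-5-phenyl-1,2-dihydropyridin-3-yl]-5-methyldihydro-2H-pyran-3(4H)-one
Conditions: allyl bromide (2.5 equiv), K2CO3, DMF, 23 °C
Reagents that add atoms: allyl bromide, SMILES C=CCBr
Why: Williamson-type O-alkylation masks the acidic N-hydroxyl and 4-hydroxyl groups as allyl ethers that tolerate the basic olefinations and can be removed later under neutral conditions.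

Step 10
Reactants: 13 (5R,6R)-6-[1,4-bis(allyloxy)-2-oxo-5-phenyl-1,2-dihydropyridin-3-yl]-5-methyldihydro-2H-pyran-3(4H)-one
Product: 15 (2Z)-2-[(5R,6R)-6-[1,4-bis(allyloxy)-2-oxo-5-phenyl-1,2-dihydropyridin-3-yl]-5-methyloxan-3-ylidene]acetaldehyde, via dioxolane acetal 14 (not isolated)
Conditions: [(1,3-dioxolan-2-yl)methyl]triphenylphosphonium bromide, KN(SiMe3)2, THF, −78 → 0 °C; then 1 M HCl, THF, 0 °C
Reagents that add atoms: [(1,3-dioxolan-2-yl)methyl]triphenylphosphonium bromide, SMILES [Br-].C1COC(O1)C[P+](c1ccccc1)(c1ccccc1)c1ccccc1; water, SMILES O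
Why: Wittig olefination of the α-alkoxy ketone with a non-stabilised ylide, for which the ylide substituent is known to end cis to the oxygen-bearing α-carbon (here C6), should give the Z exocyclic alkene, and mild acid then hydrolyses the dioxolane of 14 to the enal.

Step 11
Reactants: 16 (R)-2-methylbutanoic acid
Product: 17 (R)-2-methylbutan-1-ol
Conditions: LiAlH4, Et2O, 0 → 23 °C
Reagents that add atoms: none
Why: Hydride reduction of the carboxylic acid to the primary alcohol leaves the α-stereocentre untouched.

Step 12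
Reactants: 17 (R)-2-methylbutan-1-ol
Product: 19 ethyl (R,E)-4-methylhex-2-enoate, via (R)-2-methylbutanal 18 (not isolated)
Conditions: TEMPO (10 mol %), PhI(OAc)2, CH2Cl2, 23 °C; then Ph3P=CHCO2Et, 23 °C
Reagents that add atoms: ethyl (triphenylphosphoranylidene)acetate, SMILES CCOC(=O)C=P(c1ccccc1)(c1ccccc1)c1ccccc1
Why: Oxoammonium (TEMPO) oxidation gives the epimerisable aldehyde 18, which is trapped in the same flask by Wittig olefination with the stabilised ylide to give the E enoate without loss of the α-stereocentre.

Step 13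
Reactants: 19 ethyl (R,E)-4-methylhex-2-enoate
Product: 20 (R,E)-4-methylhex-2-en-1-ol
Conditions: i-Bu2AlH, CH2Cl2, −78 °C
Reagents that add atoms: none
Why: 1,2-Reduction of the enoate by the aluminium hydride gives the allylic alcohol and leaves the E alkene in place.

Step 14
Reactants: 20 (R,E)-4-methylhex-2-en-1-ol
Product: 21 diethyl [(R,E)-4-methylhex-2-en-1-yl]phosphonate
Conditions: P(OEt)3, ZnI2, toluene, 110 °C
Reagents that add atoms: triethyl phosphite, SMILES CCOP(OCC)OCC
Why: Zinc iodide-mediated Michaelis–Arbuzov-type conversion of the allylic alcohol (via the mixed phosphite) gives the linear E allylic phosphonate directly.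

Step 15
Reactants: 15 (2Z)-2-[(5R,6R)-6-[1,4-bis(allyloxy)-2-oxo-5-phenyl-1,2-dihydropyridin-3-yl]-5-methyloxan-3-ylidene]acetaldehyde; 21 diethyl [(R,E)-4-methylhex-2-en-1-yl]phosphonate
Product: 22 1,4-bis(allyloxy)-3-[(2R,3R,5Z)-3-methyl-5-[(2E,4E,6R)-6-methylocta-2,4-dien-1-ylidene]oxan-2-yl]-5-phenylpyridin-2(1H)-one
Conditions: LiN(SiMe3)2, THF, −78 → 0 °C
Reagents that add atoms: none
Why: Horner–Wadsworth–Emmons olefination of the enal with the lithiated allylic phosphonate forms the central double bond, expected E, and joins the two fragments without touching the existing alkenes or stereocentres.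

Step 16
Reactants: 22 1,4-bis(allyloxy)-3-[(2R,3R,5Z)-3-methyl-5-[(2E,4E,6R)-6-methylocta-2,4-dien-1-ylidene]oxan-2-yl]-5-phenylpyridin-2(1H)-one
Product: 23 1,4-dihydroxy-3-[(2R,3R,5Z)-3-methyl-5-[(2E,4E,6R)-6-methylocta-2,4-dien-1-ylidene]oxan-2-yl]-5-phenylpyridin-2(1H)-one
Conditions: Pd(PPh3)4 (5 mol %), morpholine, THF, 23 °C
Reagents that add atoms: none
Why: Tsuji–Trost deallylation: the palladium catalyst ionises both allyl ethers and morpholine traps the allyl fragments, which should release the N-hydroxyl and 4-hydroxyl groups under neutral conditions that spare the triene.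

Compound list

1 | furfuryl alcohol | OCc1ccco1 | starting material
2 | (Z)-5-hydroxy-4-oxopent-2-enal | O=C/C=C\C(=O)CO | intermediate
3 | 6-hydroxy-2H-pyran-3(6H)-one (racemic lactol) | O=C1COC(O)C=C1 | intermediate
4 | (S)-5-oxo-5,6-dihydro-2H-pyran-2-yl 2-methylpropanoate | O=C1CO[C@@H](OC(=O)C(C)C)C=C1 | intermediate
5 | (R)-6-(benzyloxy)-2H-pyran-3(6H)-one | O=C1CO[C@@H](OCc2ccccc2)C=C1 | intermediate
6 | (5R,6R)-6-(benzyloxy)-5-methyldihydro-2H-pyran-3(4H)-one | O=C1CO[C@@H](OCc2ccccc2)[C@H](C)C1 | intermediate
7 | 5-bromo-2,4-dimethoxypyridine | COc1cc(OC)c(Br)cn1 | starting material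
8 | phenylboronic acid | OB(O)c1ccccc1 | starting material
9 | 2,4-dimethoxy-5-phenylpyridine | COc1cc(OC)c(-c2ccccc2)cn1 | intermediate
10 | 2,4-dimethoxy-5-phenylpyridine 1-oxide | COc1cc(OC)c(-c2ccccc2)c[n+]1[O-] | intermediate
11 | 1,4-dihydroxy-5-phenylpyridin-2(1H)-one | O=c1cc(O)c(-c2ccccc2)cn1O | intermediate
12 | (5R,6R)-6-(1,4-dihydroxy-2-oxo-5-phenyl-1,2-dihydropyridin-3-yl)-5-methyldihydro-2H-pyran-3(4H)-one | O=C1CO[C@@H](c2c(O)c(-c3ccccc3)cn(O)c2=O)[C@H](C)C1 | intermediate
13 | (5R,6R)-6-[1,4-bis(allyloxy)-2-oxo-5-phenyl-1,2-dihydropyridin-3-yl]-5-methyldihydro-2H-pyran-3(4H)-one | O=C1CO[C@@H](c2c(OCC=C)c(-c3ccccc3)cn(OCC=C)c2=O)[C@H](C)C1 | intermediate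
14 | 1,4-bis(allyloxy)-3-[(2R,3R,5Z)-5-(1,3-dioxolan-2-ylmethylidene)-3-methyloxan-2-yl]-5-phenylpyridin-2(1H)-one (dioxolane acetal) | C1(OCCO1)/C=C2\CO[C@@H](c3c(OCC=C)c(-c4ccccc4)cn(OCC=C)c3=O)[C@H](C)C2 | intermediate
15 | (2Z)-2-[(5R,6R)-6-[1,4-bis(allyloxy)-2-oxo-5-phenyl-1,2-dihydropyridin-3-yl]-5-methyloxan-3-ylidene]acetaldehyde | O=C/C=C1\CO[C@@H](c2c(OCC=C)c(-c3ccccc3)cn(OCC=C)c2=O)[C@H](C)C1 | intermediate
16 | (R)-2-methylbutanoic acid | CC[C@@H](C)C(=O)O | starting material
17 | (R)-2-methylbutan-1-ol | CC[C@@H](C)CO | intermediate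
18 | (R)-2-methylbutanal | CC[C@@H](C)C=O | intermediate
19 | ethyl (R,E)-4-methylhex-2-enoate | CC[C@@H](C)/C=C/C(=O)OCC | intermediate
20 | (R,E)-4-methylhex-2-en-1-ol | CC[C@@H](C)/C=C/CO | intermediate
21 | diethyl [(R,E)-4-methylhex-2-en-1-yl]phosphonate | CC[C@@H](C)/C=C/CP(=O)(OCC)OCC | intermediate
22 | 1,4-bis(allyloxy)-3-[(2R,3R,5Z)-3-methyl-5-[(2E,4E,6R)-6-methylocta-2,4-dien-1-ylidene]oxan-2-yl]-5-phenylpyridin-2(1H)-one | CC[C@@H](C)/C=C/C=C/C=C1\CO[C@@H](c2c(OCC=C)c(-c3ccccc3)cn(OCC=C)c2=O)[C@H](C)C1 | intermediate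
23 | 1,4-dihydroxy-3-[(2R,3R,5Z)-3-methyl-5-[(2E,4E,6R)-6-methylocta-2,4-dien-1-ylidene]oxan-2-yl]-5-phenylpyridin-2(1H)-one | CC[C@@H](C)/C=C/C=C/C=C1\CO[C@@H](c2c(O)c(-c3ccccc3)cn(O)c2=O)[C@H](C)C1 | target

Total step count: 16. Longest linear sequence: 9 steps (steps 1, 2, 3, 4, 8, 9, 10, 15 and 16).

Steps most likely to fail

Step 10. The α-alkoxy preference of the ylide may be weaker for a cyclic ketone than for the open-chain cases on which it rests, so the exocyclic alkene could form with poor geometric control; enolisation of the ketone by the basic ylide and E/Z drift of the enal during the acidic hydrolysis are further risks. The fallback sets out from ketone 13 and replaces the kinetic Wittig by a stereospecific elimination. Lithiated [(1,3-dioxolan-2-yl)methyl]diphenylphosphine oxide (n-BuLi, THF, −78 °C) is added to 13, the diastereomeric adducts are separated by chromatography, and the diastereomer β-hydroxy phosphine oxide F1 is treated with NaH in DMF. The Horner–Wittig syn-elimination should then give acetal 14 as the single Z isomer, and hydrolysis as in step 10 returns to the route at 15.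

Step 8. Ionisation next to the electron-poor ketone may be sluggish, attack may stop at O-linked adducts, and reversible loss of a proton from the oxocarbenium ion (endocyclic enol ether) could erode the configuration of the methyl-bearing centre that controls everything else. The fallback sets out from ester 4 and forms the C–C bond before the methyl group is present. Pyridone 11, silylated in the flask with N,O-bis(trimethylsilyl)acetamide, undergoes palladium-catalysed allylic substitution with 4 (Pd2(dba)3·CHCl3, PPh3, CH2Cl2) with net retention to give, after desilylation, enone F2. Addition of Me2CuLi in the presence of Me3SiCl anti to the aryl group then returns to the route at 12.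

Step 15. The lithiated allylic phosphonate may give an E/Z mixture at the new double bond, and γ-deprotonation of the enal by the base could scramble the exocyclic alkene. The fallback sets out from allylic alcohol 20 and changes the olefination manifold. A Mitsunobu reaction with 1-phenyl-1H-tetrazole-5-thiol (PPh3, DIAD, THF) gives sulfide F3, and oxidation ((NH4)6Mo7O24·4H2O, H2O2, EtOH) gives sulfone F4. Julia–Kocienski olefination of enal 15 with F4 (KN(SiMe3)2, DME, −60 °C) returns to the route at 22.

Further compounds

F1 | step 10 | 1,4-bis(allyloxy)-3-{(2R,3R)-5-[(diphenylphosphoryl)(1,3-dioxolan-2-yl)methyl]-5-hydroxy-3-methyloxan-2-yl}-5-phenylpyridin-2(1H)-one (diastereomer whose syn-elimination gives the Z alkene) | O[C@@]1(CO[C@@H](c2c(OCC=C)c(-c3ccccc3)cn(OCC=C)c2=O)[C@H](C)C1)[C@H](P(=O)(c2ccccc2)c2ccccc2)C2OCCO2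
F2 | step 8 | (R)-6-(1,4-dihydroxy-2-oxo-5-phenyl-1,2-dihydropyridin-3-yl)-2H-pyran-3(6H)-one | O=C1CO[C@@H](c2c(O)c(-c3ccccc3)cn(O)c2=O)C=C1
F3 | step 15 | 5-{[(R,E)-4-methylhex-2-en-1-yl]sulfanyl}-1-phenyl-1H-tetrazole | CC[C@@H](C)/C=C/CSc1nnnn1-c1ccccc1
F4 | step 15 | 5-{[(R,E)-4-methylhex-2-en-1-yl]sulfonyl}-1-phenyl-1H-tetrazole | CC[C@@H](C)/C=C/CS(=O)(=O)c1nnnn1-c1ccccc1
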